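## Retrosynthetic overview

1. Last disconnection: the Z-γ-ylidenebutenolide (carotenoid numbering: ring A = C1–C6, arm C7–C8, butenolide C9, C10, C11, C19, polyene C12–C15 and C15'–C7', epoxy ring C1'–C6') is cut at C10–C11 and O–C11 into a (Z)-3-iodoacrylic acid carrying ring A and a terminal polyenyne. A Pd/Cu coupling with in situ 5-exo-dig lactonisation joins them, so the butenolide is the last ring formed.
2. The polyenyne comes from (4R,6R)-actinol: enol triflate, carbonylation, Sharpless epoxidation (oxirane ring, formed second), two C5 Horner–Wadsworth–Emmons/i-Bu2AlH cycles and one enynyl phosphonate olefination.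
3. The iodo acid comes from the ring A ester by reduction, Duboudin anti-carbomagnesiation of propargyl alcohol with iodination, and allylic oxidation.
4. Ring A is formed first and is closed at C1–C2: the silyl enol ether of a methyl ketone (C2) opens the gem-dimethylcyclopropane of (1R,3R)-chrysanthemic acid at its quaternary carbon. The cyclopropane is a temporary ring that is cleaved in the same step.
5. Enabling feature: in the cyclohexenone ring the quaternary gem-dimethyl carbon C1 lies between the ketone α-methylene C2 and the stereogenic C6–H that carries the two-carbon arm C7–C8. C1, C6 and C7 are the three ring carbons of chrysanthemic acid and C8 is its carboxyl, so the C8 acceptor makes C1 electrophilic, C6 keeps the chiral-pool configuration, and the C3 ketone supplies C2 as nucleophile.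

Key step: step 6

Remark: (1R,3R)-(+)-trans-chrysanthemic acid and (4R,6R)-actinol are taken as purchasable chiral-pool materials; the methyl-bearing carbon in 7–10 and the ring carbinol carbon in 12, 13 and 15–17 are carried as epimer mixtures (no descriptor in the SMILES) because both become sp2 again in steps 7 and 11.

## Fragment A: iodo acid 19 (contains the key step)

Step 1
Reactants: 1 (1R,3R)-2,2-dimethyl-3-(2-methylprop-1-en-1-yl)cyclopropane-1-carboxylic acid ((+)-trans-chrysanthemic acid)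
Product: 2 methyl (1R,3R)-2,2-dimethyl-3-(2-methylprop-1-en-1-yl)cyclopropane-1-carboxylate
Conditions: MeI, K2CO3, DMF, rt
Reagents that add atoms: iodomethane, CI
Why: Carboxylate O-alkylation (SN2 esterification) should give the methyl ester that later acts as the acceptor of the cyclopropane, with no stereocentre touched.

Step 2
Reactants: 2 methyl (1R,3R)-chrysanthemate
Product: 4 methyl (1R,3R)-3-formyl-2,2-dimethylcyclopropane-1-carboxylate, via secondary ozonide 3 (not isolated)
Conditions: O3, CH2Cl2, −78 °C; then Me2S, −78 °C → rt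
Reagents that add atoms: ozone, [O-][O+]=O
Why: Ozonolysis with reductive work-up should cleave the only C=C bond to the aldehyde, leaving the trans-cyclopropane (the stable isomer) and both stereocentres unchanged.

Step 3
Reactants: 4 methyl (1R,3R)-3-formyl-2,2-dimethylcyclopropane-1-carboxylate; 5 1-(triphenyl-λ5-phosphanylidene)propan-2-one
Product: 6 methyl (1R,3R)-2,2-dimethyl-3-[(1E)-3-oxobut-1-en-1-yl]cyclopropane-1-carboxylate
Conditions: CH2Cl2, 40 °C
Reagents that add atoms: none
Why: Wittig olefination with a stabilised ylide should give the E-enone and should not touch the hindered ester.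

Step 4
Reactants: 6 methyl (1R,3R)-2,2-dimethyl-3-[(1E)-3-oxobut-1-en-1-yl]cyclopropane-1-carboxylate
Product: 7 methyl (1R,3R)-2,2-dimethyl-3-[(2RS)-4-oxopentan-2-yl]cyclopropane-1-carboxylate
Conditions: Me2CuLi (from MeLi, CuI), Et2O, −78 → −30 °C; aq. NH4Cl
Reagents that add atoms: lithium dimethylcuprate, [Li+].C[Cu-]C
Why: Gilman cuprate conjugate addition should place the future C5 methyl group without attacking the ester; the new centre forms as an epimer mixture that is inconsequential because C5 becomes sp2 in step 7.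

Step 5
Reactants: 7 methyl (1R,3R)-2,2-dimethyl-3-[(2RS)-4-oxopentan-2-yl]cyclopropane-1-carboxylate
Product: 8 methyl (1R,3R)-2,2-dimethyl-3-[(2RS)-4-[(trimethylsilyl)oxy]pent-4-en-2-yl]cyclopropane-1-carboxylate
Conditions: LiN(iPr)2, THF, −78 °C; Me3SiCl, Et3N, −78 → 0 °C; cold aq. NaHCO3, pentane
Reagents that add atoms: chlorotrimethylsilane, C[Si](C)(C)Cl
Why: Kinetic enolisation of the methyl ketone on the methyl side and O-silylation (kinetic silyl enol ether formation) should be faster than deprotonation at the branched methylene or at the cyclopropane C–H next to the ester.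

Step 6
Reactants: 8 methyl (1R,3R)-2,2-dimethyl-3-[(2RS)-4-[(trimethylsilyl)oxy]pent-4-en-2-yl]cyclopropane-1-carboxylate
Product: 10 methyl 2-[(1S,6RS)-2,2,6-trimethyl-4-oxocyclohexyl]acetate, via trichlorotitanium ester enolate 9 (not isolated)
Conditions: TiCl4 (1.2 equiv), CH2Cl2 (0.01 M), −78 → −20 °C; aq. NaHCO3
Reagents that add atoms: none
Why: Proposed new method: TiCl4 binds the ester carbonyl and polarises the cyclopropane bond between the ester-bearing carbon (C7) and the gem-dimethyl carbon (C1), so that C1 gains tertiary-cation character and is attacked from the backside by the terminal carbon (C2) of the tethered silyl enol ether while C7 leaves as a titanium ester enolate with loss of Me3SiCl, a homo-Mukaiyama–Michael ring opening. The closest known reactions are the Lewis-acid opening of donor–acceptor cyclopropanes by silyl enol ethers, the acid-induced heterolysis of this same bond in chrysanthemates (pyrocine formation) and the Reetz α-tert-alkylation of silyl enol ethers, into which even a stepwise tertiary chloride or cation path would funnel. The cyclohexanone closes in a 6-(enolexo)-exo-tet mode, since the breaking C1–C7 bond is exocyclic and the backside trajectory at C1 makes an angle of about 120° with the C1–C6 bond, which suits a six-membered ring. No stereocentre is created (C1 carries two methyl groups, C2 is a methylene), and C6 keeps the chiral-pool configuration because none of its bonds is broken. The step needs cleavage of C1–C7 and not of C6–C7, secured by the tertiary gem-dimethyl donor at C1 against a secondary C6 with a saturated non-donating side chain; it needs C- and not O-alkylation (six- against eight-membered ring); and it needs ring closure to outrun 1,2-hydride shift or proton loss, which the intramolecular nucleophile, low temperature and high dilution favour, while acylation at the ester is geometrically excluded by the trans arrangement on the cyclopropane.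

Step 7
Reactants: 10 methyl 2-[(1S,6RS)-2,2,6-trimethyl-4-oxocyclohexyl]acetate
Product: 11 methyl 2-[(1R)-2,6,6-trimethyl-4-oxocyclohex-2-en-1-yl]acetate
Conditions: Pd(OCOCF3)2 (5 mol %), DMSO (10 mol %), O2 (1 atm), AcOH, 80 °C
Reagents that add atoms: none
Why: Aerobic palladium-catalysed α,β-dehydrogenation of a cyclohexanone (Stahl type, palladium enolate then β-hydride elimination) can only give the C4=C5 enone because the other α-carbon is flanked by the quaternary C1, so both C5 epimers should converge and C6 is not touched.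

Step 8
Reactants: 11 methyl 2-[(1R)-2,6,6-trimethyl-4-oxocyclohex-2-en-1-yl]acetate
Product: 12 (1RS,4R)-4-(2-hydroxyethyl)-3,5,5-trimethylcyclohex-2-en-1-ol
Conditions: i-Bu2AlH (5 equiv), CH2Cl2, −78 → 0 °C; aq. potassium sodium tartrate
Reagents that add atoms: none
Why: Hydride reduction with i-Bu2AlH should take the ester to the primary alcohol and the enone by 1,2-addition to the allylic alcohol, which masks the ketone for the Grignard step; the carbinol centre forms as a mixture that is re-oxidised in step 11.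

Step 9
Reactants: 12 (1RS,4R)-4-(2-hydroxyethyl)-3,5,5-trimethylcyclohex-2-en-1-ol
Product: 13 (1RS,4R)-4-(2-bromoethyl)-3,5,5-trimethylcyclohex-2-en-1-ol
Conditions: CBr4 (1.05 equiv), PPh3 (1.1 equiv), CH2Cl2, −40 → 0 °C
Reagents that add atoms: tetrabromomethane, BrC(Br)(Br)Br
Why: Appel bromination (SN2 on the oxyphosphonium ion) should be faster at the unhindered primary hydroxyl than at the secondary ring hydroxyl when one equivalent is used cold.

Step 10
Reactants: 13 (1RS,4R)-4-(2-bromoethyl)-3,5,5-trimethylcyclohex-2-en-1-ol; 14 prop-2-yn-1-ol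
Product: 17 (2Z)-2-{2-[(1R,4RS)-4-hydroxy-2,6,6-trimethylcyclohex-2-en-1-yl]ethyl}-3-iodoprop-2-en-1-ol, via alkoxide Grignard reagent 15 (not isolated), via vinylmagnesium chelate 16 (not isolated)
Conditions: i-PrMgCl (1 equiv), THF, −20 °C, then Mg, 35 °C; add to 14/i-PrMgCl (1 equiv), CuI (10 mol %), THF, 0 °C → rt; then I2, −40 → 0 °C; aq. Na2S2O3/NH4Cl
Reagents that add atoms: iodine, II
Why: Duboudin copper-catalysed anti-carbomagnesiation of the magnesium alkoxide of propargyl alcohol should put the alkyl group on the internal carbon and magnesium on the terminal carbon cis to CH2O (five-membered chelate), and iodinolysis with retention should give the Z-iodoalkene, the ring hydroxyl being carried as its magnesium alkoxide.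

Step 11
Reactants: 17 (2Z)-2-{2-[(1R,4RS)-4-hydroxy-2,6,6-trimethylcyclohex-2-en-1-yl]ethyl}-3-iodoprop-2-en-1-ol
Product: 18 (2Z)-3-iodo-2-{2-[(1R)-2,6,6-trimethyl-4-oxocyclohex-2-en-1-yl]ethyl}prop-2-enal
Conditions: MnO2 (activated, excess), CH2Cl2, rt, dark
Reagents that add atoms: none
Why: Allylic oxidation with MnO2 should take the primary allylic alcohol to the enal and the ring allylic alcohol back to the enone, which removes the carbinol mixture and keeps the iodoalkene geometry.

Step 12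
Reactants: 18 (2Z)-3-iodo-2-{2-[(1R)-2,6,6-trimethyl-4-oxocyclohex-2-en-1-yl]ethyl}prop-2-enal
Product: 19 (2Z)-3-iodo-2-{2-[(1R)-2,6,6-trimethyl-4-oxocyclohex-2-en-1-yl]ethyl}prop-2-enoic acid
Conditions: NaClO2, NaH2PO4, 2-methylbut-2-ene, t-BuOH/H2O, 0 °C → rt
Reagents that add atoms: sodium chlorite, [Na+].[O-]Cl=O
Why: Pinnick oxidation should convert the enal into the acid without affecting the enone, the vinyl iodide or the Z geometry, the alkene additive scavenging HOCl.

## Fragment B: polyenyne 38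

Step 13
Reactants: 20 (4R,6R)-4-hydroxy-2,2,6-trimethylcyclohexan-1-one ((−)-actinol)
Product: 21 (4R,6R)-4-[(tert-butyldimethylsilyl)oxy]-2,2,6-trimethylcyclohexan-1-one
Conditions: t-BuMe2SiCl, imidazole, DMF, rt
Reagents that add atoms: tert-butyl(chloro)dimethylsilane, CC(C)(C)[Si](C)(C)Cl
Why: Imidazole-promoted silylation should protect the secondary alcohol, whose configuration becomes that of C3' of the target.

Step 14
Reactants: 21 (4R,6R)-4-[(tert-butyldimethylsilyl)oxy]-2,2,6-trimethylcyclohexan-1-one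
Product: 22 (4R)-4-[(tert-butyldimethylsilyl)oxy]-2,6,6-trimethylcyclohex-1-en-1-yl trifluoromethanesulfonate
Conditions: KN(SiMe3)2, THF, −78 °C; PhNTf2, −78 → 0 °C
Reagents that add atoms: N-phenylbis(trifluoromethanesulfonimide), O=S(=O)(N(c1ccccc1)S(=O)(=O)C(F)(F)F)C(F)(F)F
Why: Enolisation can occur only toward the methyl-bearing carbon (the other α-carbon is quaternary), so O-triflation of the enolate should give a single tetrasubstituted enol triflate and leave the silyloxy centre untouched.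

Step 15
Reactants: 22 (4R)-4-[(tert-butyldimethylsilyl)oxy]-2,6,6-trimethylcyclohex-1-en-1-yl trifluoromethanesulfonate
Product: 23 methyl (4R)-4-[(tert-butyldimethylsilyl)oxy]-2,6,6-trimethylcyclohex-1-ene-1-carboxylate
Conditions: Pd(OAc)2 (5 mol %), PPh3, CO (1 atm), MeOH, Et3N, DMF, 60 °C
Reagents that add atoms: carbon monoxide, [C-]#[O+]; methanol, CO
Why: Palladium-catalysed methoxycarbonylation of the vinyl triflate (oxidative addition, CO insertion, methanolysis) should install the C7' carbon.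

Step 16
Reactants: 23 methyl (4R)-4-[(tert-butyldimethylsilyl)oxy]-2,6,6-trimethylcyclohex-1-ene-1-carboxylate
Product: 24 [(4R)-4-[(tert-butyldimethylsilyl)oxy]-2,6,6-trimethylcyclohex-1-en-1-yl]methanol
Conditions: i-Bu2AlH, CH2Cl2, −78 → 0 °C; aq. potassium sodium tartrate
Reagents that add atoms: none
Why: Hydride reduction of the conjugated ester with i-Bu2AlH should give the allylic alcohol needed to direct the epoxidation.

Step 17
Reactants: 24 [(4R)-4-[(tert-butyldimethylsilyl)oxy]-2,6,6-trimethylcyclohex-1-en-1-yl]methanol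
Product: 25 [(1R,4S,6R)-4-[(tert-butyldimethylsilyl)oxy]-2,2,6-trimethyl-7-oxabicyclo[4.1.0]heptan-1-yl]methanol
Conditions: Ti(OiPr)4 (20 mol %), D-(−)-diethyl tartrate (24 mol %), t-BuOOH, 4 Å MS, CH2Cl2, −20 °C
Reagents that add atoms: tert-butyl hydroperoxide, CC(C)(C)OO
Why: Sharpless asymmetric epoxidation with D-(−)-tartrate should deliver oxygen to the alkene face anti to the silyloxy group (reagent control matched with the substrate bias), which sets both oxirane carbons as 5'R,6'S in carotenoid numbering.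

Step 18
Reactants: 25 [(1R,4S,6R)-4-[(tert-butyldimethylsilyl)oxy]-2,2,6-trimethyl-7-oxabicyclo[4.1.0]heptan-1-yl]methanol
Product: 26 (1S,4S,6R)-4-[(tert-butyldimethylsilyl)oxy]-2,2,6-trimethyl-7-oxabicyclo[4.1.0]heptane-1-carbaldehyde
Conditions: Pr4N[RuO4] (5 mol %), N-methylmorpholine N-oxide, 4 Å MS, CH2Cl2, rt
Reagents that add atoms: none
Why: Ley–Griffith oxidation is non-acidic, so the epoxide should survive, and the aldehyde has no α-hydrogen to epimerise.

Step 19
Reactants: 26 (1S,4S,6R)-4-[(tert-butyldimethylsilyl)oxy]-2,2,6-trimethyl-7-oxabicyclo[4.1.0]heptane-1-carbaldehyde; 27 diethyl [(2E)-3-cyano-2-methylprop-2-en-1-yl]phosphonate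
Product: 28 (2E,4E)-5-[(1S,4S,6R)-4-[(tert-butyldimethylsilyl)oxy]-2,2,6-trimethyl-7-oxabicyclo[4.1.0]heptan-1-yl]-3-methylpenta-2,4-dienenitrile
Conditions: NaH, THF, 0 °C → rt
Reagents that add atoms: none
Why: Horner–Wadsworth–Emmons olefination with the C5 nitrile phosphonate should form the C7'=C8' bond E and give mainly the E trisubstituted alkene because the allyl anion of the reagent equilibrates, the minor Z isomer being removed by chromatography.

Step 20
Reactants: 28 (2E,4E)-5-[(1S,4S,6R)-4-[(tert-butyldimethylsilyl)oxy]-2,2,6-trimethyl-7-oxabicyclo[4.1.0]heptan-1-yl]-3-methylpenta-2,4-dienenitrile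
Product: 29 (2E,4E)-5-[(1S,4S,6R)-4-[(tert-butyldimethylsilyl)oxy]-2,2,6-trimethyl-7-oxabicyclo[4.1.0]heptan-1-yl]-3-methylpenta-2,4-dienal
Conditions: i-Bu2AlH (1.3 equiv), toluene, −78 °C; wet SiO2, 0 °C
Reagents that add atoms: water, O
Why: Partial reduction of the nitrile with i-Bu2AlH to the aluminium aldimine and near-neutral hydrolysis should give the dienal while the acid-sensitive vinyl epoxide and the silyl ether are kept.

Step 21
Reactants: 29 (2E,4E)-5-[(1S,4S,6R)-4-[(tert-butyldimethylsilyl)oxy]-2,2,6-trimethyl-7-oxabicyclo[4.1.0]heptan-1-yl]-3-methylpenta-2,4-dienal; 27 diethyl [(2E)-3-cyano-2-methylprop-2-en-1-yl]phosphonate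
Product: 30 (2E,4E,6E,8E)-9-[(1S,4S,6R)-4-[(tert-butyldimethylsilyl)oxy]-2,2,6-trimethyl-7-oxabicyclo[4.1.0]heptan-1-yl]-3,7-dimethylnona-2,4,6,8-tetraenenitrile
Conditions: NaH, THF, 0 °C → rt
Reagents that add atoms: none
Why: A second Horner–Wadsworth–Emmons olefination should form the C11'=C12' bond E and again give mainly the E trisubstituted alkene.

Step 22
Reactants: 30 (2E,4E,6E,8E)-9-[(1S,4S,6R)-4-[(tert-butyldimethylsilyl)oxy]-2,2,6-trimethyl-7-oxabicyclo[4.1.0]heptan-1-yl]-3,7-dimethylnona-2,4,6,8-tetraenenitrile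
Product: 31 (2E,4E,6E,8E)-9-[(1S,4S,6R)-4-[(tert-butyldimethylsilyl)oxy]-2,2,6-trimethyl-7-oxabicyclo[4.1.0]heptan-1-yl]-3,7-dimethylnona-2,4,6,8-tetraenal
Conditions: i-Bu2AlH (1.3 equiv), toluene, −78 °C; wet SiO2, 0 °C
Reagents that add atoms: water, O
Why: The same nitrile-to-aldehyde reduction with i-Bu2AlH should give the C20 tetraenal without touching the epoxide.

Step 23
Reactants: 32 (2E)-3-methylpent-2-en-4-yn-1-ol
Product: 34 (2E)-3-methyl-5-(trimethylsilyl)pent-2-en-4-yn-1-ol, via bis-silylated enynol 33 (not isolated)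
Conditions: n-BuLi (2.1 equiv), THF, −78 °C; Me3SiCl (2.2 equiv), → rt; 1 M aq. HCl, rt
Reagents that add atoms: chlorotrimethylsilane, C[Si](C)(C)Cl
Why: Double deprotonation and bis-silylation followed by selective acid hydrolysis of the labile O–Si bond should leave the alkyne C-silylated.

Step 24
Reactants: 34 (2E)-3-methyl-5-(trimethylsilyl)pent-2-en-4-yn-1-ol
Product: 35 [(3E)-5-bromo-3-methylpent-3-en-1-yn-1-yl]trimethylsilane
Conditions: CBr4, PPh3, CH2Cl2, 0 °C
Reagents that add atoms: tetrabromomethane, BrC(Br)(Br)Br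
Why: Appel bromination should convert the primary allylic alcohol into the bromide under neutral conditions with the E geometry kept.

Step 25
Reactants: 35 [(3E)-5-bromo-3-methylpent-3-en-1-yn-1-yl]trimethylsilane
Product: 36 diethyl [(2E)-3-methyl-5-(trimethylsilyl)pent-2-en-4-yn-1-yl]phosphonate
Conditions: P(OEt)3, neat, 110 °C
Reagents that add atoms: triethyl phosphite, CCOP(OCC)OCC
Why: Michaelis–Arbuzov reaction of the primary allylic bromide should give the phosphonate by SN2 attack of phosphorus and loss of bromoethane.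

Step 26
Reactants: 31 (2E,4E,6E,8E)-9-[(1S,4S,6R)-4-[(tert-butyldimethylsilyl)oxy]-2,2,6-trimethyl-7-oxabicyclo[4.1.0]heptan-1-yl]-3,7-dimethylnona-2,4,6,8-tetraenal; 36 diethyl [(2E)-3-methyl-5-(trimethylsilyl)pent-2-en-4-yn-1-yl]phosphonate
Product: 37 tert-butyl(dimethyl){[(1R,3S,6S)-1,5,5-trimethyl-6-[(1E,3E,5E,7E,9E,11E)-3,7,12-trimethyl-14-(trimethylsilyl)tetradeca-1,3,5,7,9,11-hexaen-13-yn-1-yl]-7-oxabicyclo[4.1.0]heptan-3-yl]oxy}silane
Conditions: NaN(SiMe3)2, THF, −78 → 0 °C
Reagents that add atoms: none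
Why: Horner–Wadsworth–Emmons olefination with the allylic phosphonate should form the central C15=C15' bond with E preference, any minor Z isomer being removed by chromatography or equilibrated thermally.

Step 27
Reactants: 37 doubly silylated polyenyne
Product: 38 (1R,3S,6S)-1,5,5-trimethyl-6-[(1E,3E,5E,7E,9E,11E)-3,7,12-trimethyltetradeca-1,3,5,7,9,11-hexaen-13-yn-1-yl]-7-oxabicyclo[4.1.0]heptan-3-ol
Conditions: Bu4NF (2.5 equiv), THF, 0 °C → rt
Reagents that add atoms: none
Why: Fluoride-mediated desilylation should remove the alkynyl silyl group and the silyl ether in one operation, and the epoxide and polyene are stable to fluoride.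

## Union

Step 28
Reactants: 19 (2Z)-3-iodo-2-{2-[(1R)-2,6,6-trimethyl-4-oxocyclohex-2-en-1-yl]ethyl}prop-2-enoic acid; 38 (1R,3S,6S)-1,5,5-trimethyl-6-[(1E,3E,5E,7E,9E,11E)-3,7,12-trimethyltetradeca-1,3,5,7,9,11-hexaen-13-yn-1-yl]-7-oxabicyclo[4.1.0]heptan-3-ol
Product: 40 (5Z)-5-{(2E,4E,6E,8E,10E,12E)-13-[(1S,4S,6R)-4-hydroxy-2,2,6-trimethyl-7-oxabicyclo[4.1.0]heptan-1-yl]-2,7,11-trimethyltrideca-2,4,6,8,10,12-hexaen-1-ylidene}-3-{2-[(1R)-2,6,6-trimethyl-4-oxocyclohex-2-en-1-yl]ethyl}furan-2(5H)-one (target), via enynoic acid 39 (not isolated)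
Conditions: Pd(PPh3)4 (5 mol %), CuI (10 mol %), Et3N, MeCN, rt, Ar, dark
Reagents that add atoms: none
Why: Sonogashira coupling of the Z-iodoacrylic acid with the terminal alkyne, followed in the same flask by metal-promoted anti addition of the cis carboxylate across the alkyne in the 5-exo-dig mode, should give the Z-γ-ylidenebutenolide under conditions (amine base, room temperature) that the enone, epoxide, free hydroxyl and polyene tolerate.

## Compound list

1 | (1R,3R)-2,2-dimethyl-3-(2-methylprop-1-en-1-yl)cyclopropane-1-carboxylic acid ((+)-trans-chrysanthemic acid) | CC(C)=C[C@@H]1[C@H](C1(C)C)C(=O)O | starting material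
2 | methyl (1R,3R)-2,2-dimethyl-3-(2-methylprop-1-en-1-yl)cyclopropane-1-carboxylate | CC(C)=C[C@@H]1[C@H](C1(C)C)C(=O)OC | intermediate
3 | methyl (1R,3R)-3-(5,5-dimethyl-1,2,4-trioxolan-3-yl)-2,2-dimethylcyclopropane-1-carboxylate (secondary ozonide) | CC1(C)OOC(O1)[C@@H]2[C@H](C2(C)C)C(=O)OC | intermediate (not isolated)
4 | methyl (1R,3R)-3-formyl-2,2-dimethylcyclopropane-1-carboxylate | O=C[C@@H]1[C@H](C1(C)C)C(=O)OC | intermediate
5 | 1-(triphenyl-λ5-phosphanylidene)propan-2-one | CC(=O)C=P(c1ccccc1)(c1ccccc1)c1ccccc1 | starting material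
6 | methyl (1R,3R)-2,2-dimethyl-3-[(1E)-3-oxobut-1-en-1-yl]cyclopropane-1-carboxylate | CC(=O)/C=C/[C@@H]1[C@H](C1(C)C)C(=O)OC | intermediate
7 | methyl (1R,3R)-2,2-dimethyl-3-[(2RS)-4-oxopentan-2-yl]cyclopropane-1-carboxylate | CC(=O)CC(C)[C@@H]1[C@H](C1(C)C)C(=O)OC | intermediate
8 | methyl (1R,3R)-2,2-dimethyl-3-[(2RS)-4-[(trimethylsilyl)oxy]pent-4-en-2-yl]cyclopropane-1-carboxylate | C=C(O[Si](C)(C)C)CC(C)[C@@H]1[C@H](C1(C)C)C(=O)OC | intermediate
9 | trichlorotitanium enolate of the methyl ester 10 (O-titanated ketene acetal) | COC(O[Ti](Cl)(Cl)Cl)=C[C@H]1C(C)CC(=O)CC1(C)C | intermediate (not isolated)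
10 | methyl 2-[(1S,6RS)-2,2,6-trimethyl-4-oxocyclohexyl]acetate | COC(=O)C[C@H]1C(C)CC(=O)CC1(C)C | intermediate
11 | methyl 2-[(1R)-2,6,6-trimethyl-4-oxocyclohex-2-en-1-yl]acetate | COC(=O)C[C@H]1C(C)=CC(=O)CC1(C)C | intermediate
12 | (1RS,4R)-4-(2-hydroxyethyl)-3,5,5-trimethylcyclohex-2-en-1-ol | OCC[C@H]1C(C)=CC(O)CC1(C)C | intermediate
13 | (1RS,4R)-4-(2-bromoethyl)-3,5,5-trimethylcyclohex-2-en-1-ol | BrCC[C@H]1C(C)=CC(O)CC1(C)C | intermediate
14 | prop-2-yn-1-ol | C#CCO | starting material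
15 | bromomagnesium alkyl / chloromagnesium alkoxide reagent from 13 | Br[Mg]CC[C@H]1C(C)=CC(O[Mg]Cl)CC1(C)C | intermediate (not isolated)
16 | (Z)-vinylmagnesium bromide bis(chloromagnesium alkoxide) from 15 and 14 | Cl[Mg]OC/C(CC[C@H]1C(C)=CC(O[Mg]Cl)CC1(C)C)=C\[Mg]Br | intermediate (not isolated)
17 | (2Z)-2-{2-[(1R,4RS)-4-hydroxy-2,6,6-trimethylcyclohex-2-en-1-yl]ethyl}-3-iodoprop-2-en-1-ol | OC/C(CC[C@H]1C(C)=CC(O)CC1(C)C)=C\I | intermediate
18 | (2Z)-3-iodo-2-{2-[(1R)-2,6,6-trimethyl-4-oxocyclohex-2-en-1-yl]ethyl}prop-2-enal | O=C/C(CC[C@H]1C(C)=CC(=O)CC1(C)C)=C\I | intermediate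
19 | (2Z)-3-iodo-2-{2-[(1R)-2,6,6-trimethyl-4-oxocyclohex-2-en-1-yl]ethyl}prop-2-enoic acid | OC(=O)/C(CC[C@H]1C(C)=CC(=O)CC1(C)C)=C\I | intermediate
20 | (4R,6R)-4-hydroxy-2,2,6-trimethylcyclohexan-1-one ((−)-actinol) | O=C1C(C)(C)C[C@H](O)C[C@H]1C | starting material
21 | (4R,6R)-4-[(tert-butyldimethylsilyl)oxy]-2,2,6-trimethylcyclohexan-1-one | O=C1C(C)(C)C[C@H](O[Si](C)(C)C(C)(C)C)C[C@H]1C | intermediate
22 | (4R)-4-[(tert-butyldimethylsilyl)oxy]-2,6,6-trimethylcyclohex-1-en-1-yl trifluoromethanesulfonate | CC1=C(OS(=O)(=O)C(F)(F)F)C(C)(C)C[C@H](O[Si](C)(C)C(C)(C)C)C1 | intermediate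
23 | methyl (4R)-4-[(tert-butyldimethylsilyl)oxy]-2,6,6-trimethylcyclohex-1-ene-1-carboxylate | CC1=C(C(=O)OC)C(C)(C)C[C@H](O[Si](C)(C)C(C)(C)C)C1 | intermediate
24 | [(4R)-4-[(tert-butyldimethylsilyl)oxy]-2,6,6-trimethylcyclohex-1-en-1-yl]methanol | CC1=C(CO)C(C)(C)C[C@H](O[Si](C)(C)C(C)(C)C)C1 | intermediate
25 | [(1R,4S,6R)-4-[(tert-butyldimethylsilyl)oxy]-2,2,6-trimethyl-7-oxabicyclo[4.1.0]heptan-1-yl]methanol | OC[C@@]12O[C@]1(C)C[C@@H](O[Si](C)(C)C(C)(C)C)CC2(C)C | intermediate
26 | (1S,4S,6R)-4-[(tert-butyldimethylsilyl)oxy]-2,2,6-trimethyl-7-oxabicyclo[4.1.0]heptane-1-carbaldehyde | O=C[C@@]12O[C@]1(C)C[C@@H](O[Si](C)(C)C(C)(C)C)CC2(C)C | intermediate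
27 | diethyl [(2E)-3-cyano-2-methylprop-2-en-1-yl]phosphonate (commercial E/Z mixture usable) | CCOP(=O)(OCC)C/C(C)=C/C#N | starting material
28 | (2E,4E)-5-[(1S,4S,6R)-4-[(tert-butyldimethylsilyl)oxy]-2,2,6-trimethyl-7-oxabicyclo[4.1.0]heptan-1-yl]-3-methylpenta-2,4-dienenitrile | N#C/C=C(C)/C=C/[C@@]12O[C@]1(C)C[C@@H](O[Si](C)(C)C(C)(C)C)CC2(C)C | intermediate
29 | (2E,4E)-5-[(1S,4S,6R)-4-[(tert-butyldimethylsilyl)oxy]-2,2,6-trimethyl-7-oxabicyclo[4.1.0]heptan-1-yl]-3-methylpenta-2,4-dienal | O=C/C=C(C)/C=C/[C@@]12O[C@]1(C)C[C@@H](O[Si](C)(C)C(C)(C)C)CC2(C)C | intermediate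
30 | (2E,4E,6E,8E)-9-[(1S,4S,6R)-4-[(tert-butyldimethylsilyl)oxy]-2,2,6-trimethyl-7-oxabicyclo[4.1.0]heptan-1-yl]-3,7-dimethylnona-2,4,6,8-tetraenenitrile | N#C/C=C(C)/C=C/C=C(C)/C=C/[C@@]12O[C@]1(C)C[C@@H](O[Si](C)(C)C(C)(C)C)CC2(C)C | intermediate
31 | (2E,4E,6E,8E)-9-[(1S,4S,6R)-4-[(tert-butyldimethylsilyl)oxy]-2,2,6-trimethyl-7-oxabicyclo[4.1.0]heptan-1-yl]-3,7-dimethylnona-2,4,6,8-tetraenal | O=C/C=C(C)/C=C/C=C(C)/C=C/[C@@]12O[C@]1(C)C[C@@H](O[Si](C)(C)C(C)(C)C)CC2(C)C | intermediate
32 | (2E)-3-methylpent-2-en-4-yn-1-ol | C#C/C(C)=C/CO | starting material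
33 | trimethyl{[(2E)-3-methyl-5-(trimethylsilyl)pent-2-en-4-yn-1-yl]oxy}silane | C[Si](C)(C)C#C/C(C)=C/CO[Si](C)(C)C | intermediate (not isolated)
34 | (2E)-3-methyl-5-(trimethylsilyl)pent-2-en-4-yn-1-ol | C[Si](C)(C)C#C/C(C)=C/CO | intermediate
35 | [(3E)-5-bromo-3-methylpent-3-en-1-yn-1-yl]trimethylsilane | C[Si](C)(C)C#C/C(C)=C/CBr | intermediate
36 | diethyl [(2E)-3-methyl-5-(trimethylsilyl)pent-2-en-4-yn-1-yl]phosphonate | CCOP(=O)(OCC)C/C=C(C)/C#C[Si](C)(C)C | intermediate
37 | tert-butyl(dimethyl){[(1R,3S,6S)-1,5,5-trimethyl-6-[(1E,3E,5E,7E,9E,11E)-3,7,12-trimethyl-14-(trimethylsilyl)tetradeca-1,3,5,7,9,11-hexaen-13-yn-1-yl]-7-oxabicyclo[4.1.0]heptan-3-yl]oxy}silane | C[Si](C)(C)C#C/C(C)=C/C=C/C=C(C)/C=C/C=C(C)/C=C/[C@@]12O[C@]1(C)C[C@@H](O[Si](C)(C)C(C)(C)C)CC2(C)C | intermediate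
38 | (1R,3S,6S)-1,5,5-trimethyl-6-[(1E,3E,5E,7E,9E,11E)-3,7,12-trimethyltetradeca-1,3,5,7,9,11-hexaen-13-yn-1-yl]-7-oxabicyclo[4.1.0]heptan-3-ol | C#C/C(C)=C/C=C/C=C(C)/C=C/C=C(C)/C=C/[C@@]12O[C@]1(C)C[C@@H](O)CC2(C)C | intermediate
39 | (2Z,6E,8E,10E,12E,14E,16E)-17-[(1S,4S,6R)-4-hydroxy-2,2,6-trimethyl-7-oxabicyclo[4.1.0]heptan-1-yl]-6,11,15-trimethyl-2-{2-[(1R)-2,6,6-trimethyl-4-oxocyclohex-2-en-1-yl]ethyl}heptadeca-2,6,8,10,12,14,16-heptaen-4-ynoic acid | OC(=O)/C(CC[C@H]1C(C)=CC(=O)CC1(C)C)=C\C#C/C(C)=C/C=C/C=C(C)/C=C/C=C(C)/C=C/[C@@]12O[C@]1(C)C[C@@H](O)CC2(C)C | intermediate (not isolated)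
40 | (5Z)-5-{(2E,4E,6E,8E,10E,12E)-13-[(1S,4S,6R)-4-hydroxy-2,2,6-trimethyl-7-oxabicyclo[4.1.0]heptan-1-yl]-2,7,11-trimethyltrideca-2,4,6,8,10,12-hexaen-1-ylidene}-3-{2-[(1R)-2,6,6-trimethyl-4-oxocyclohex-2-en-1-yl]ethyl}furan-2(5H)-one | CC1=CC(=O)CC(C)(C)[C@H]1CCC1=C/C(=C/C(C)=C/C=C/C=C(C)/C=C/C=C(C)/C=C/[C@@]23O[C@]2(C)C[C@@H](O)CC3(C)C)OC1=O | target

## Step count and risks

Total step count: 28 (12 to iodo acid 19, 15 to polyenyne 38 including 3 for phosphonate 36, 1 union).
Longest linear sequence: 13 steps (steps 1–12 and 28; equally steps 13–22 and 26–28).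

Steps most likely to fail:

1. Step 6 (the step that carries the proposed new method). The cyclopropane may ionise without timely ring closure, followed by 1,2-hydride shift from C6 or proton loss to an alkene; the silyl enol ether may also be consumed by the Lewis acid or by intermolecular Mukaiyama aldol addition before it cyclises. The fallback uses known chemistry and still closes the ring at C1–C2. It sets out from 7: saponification (LiOH, THF/H2O) gives the cyclopropane keto acid F1. Acid treatment (TsOH, toluene, 80 °C) triggers the pyrocine-type rearrangement of the cyclopropane acid to the γ-lactone F2, in which the carboxyl oxygen has captured the gem-dimethyl carbon and C6 is untouched. HCl in MeOH opens the tertiary lactone to the tertiary chloride methyl ester F3. Kinetic silylation (LiN(iPr)2, Me3SiCl, −78 °C) gives the silyl enol ether F4. TiCl4 in CH2Cl2 at −78 °C then effects an intramolecular Reetz α-tert-alkylation, which comes back to the route at 10.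

2. Step 10. Magnesium insertion may be sluggish and accompanied by Wurtz coupling in the presence of the magnesium alkoxide, and proton transfer may quench the carbomagnesiation; step 9 also relies on kinetic discrimination of two hydroxyls. The fallback protects the ring oxygen and generates the organomagnesium by halogen–lithium exchange. It sets out from 11: Luche reduction (NaBH4, CeCl3, MeOH) gives the hydroxy ester F5, and silylation (t-BuMe2SiCl, imidazole) gives the silyl ether F6. Reduction with i-Bu2AlH gives the primary alcohol F7, and I2/PPh3/imidazole gives the iodide F8. Exchange with t-BuLi (2 equiv, Et2O, −78 °C), transmetallation with MgBr2·OEt2, the same copper-catalysed addition to the magnesium alkoxide of 14 and iodinolysis give the silylated Z-iodo alcohol F9. Bu4NF then returns to the route at 17.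

3. Step 28. Lactonisation may take the 6-endo course to a 2-pyranone, the polyenyne may homocouple oxidatively, and the polyene may isomerise or degrade while the tandem process runs. The fallback separates coupling from ring closure. It sets out from 19: Me3SiCHN2 (MeOH/toluene) gives the methyl ester F10. Sonogashira coupling with 38 (Pd(PPh3)4, CuI, Et3N) gives the Z-enynoate F11, which cannot cyclise. LiOH (THF/H2O, 0 °C) gives the acid and comes back to the route at 39, now isolated. Catalytic AgNO3 in acetone, a cyclisation known to be selective for the 5-exo anti mode, then gives 40.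

## Further compounds

F1 | step 6 | (1R,3R)-2,2-dimethyl-3-[(2RS)-4-oxopentan-2-yl]cyclopropane-1-carboxylic acid | CC(=O)CC(C)[C@@H]1[C@H](C1(C)C)C(=O)O
F2 | step 6 | (4S)-5,5-dimethyl-4-[(2RS)-4-oxopentan-2-yl]oxolan-2-one | O=C1C[C@@H](C(C)CC(C)=O)C(C)(C)O1
F3 | step 6 | methyl (3S)-4-chloro-4-methyl-3-[(2RS)-4-oxopentan-2-yl]pentanoate | COC(=O)C[C@@H](C(C)CC(C)=O)C(C)(C)Cl
F4 | step 6 | methyl (3S)-4-chloro-4-methyl-3-[(2RS)-4-[(trimethylsilyl)oxy]pent-4-en-2-yl]pentanoate | COC(=O)C[C@@H](C(C)CC(=C)O[Si](C)(C)C)C(C)(C)Cl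
F5 | step 10 | methyl 2-[(1R,4RS)-4-hydroxy-2,6,6-trimethylcyclohex-2-en-1-yl]acetate | COC(=O)C[C@H]1C(C)=CC(O)CC1(C)C
F6 | step 10 | methyl 2-[(1R,4RS)-4-[(tert-butyldimethylsilyl)oxy]-2,6,6-trimethylcyclohex-2-en-1-yl]acetate | COC(=O)C[C@H]1C(C)=CC(O[Si](C)(C)C(C)(C)C)CC1(C)C
F7 | step 10 | 2-[(1R,4RS)-4-[(tert-butyldimethylsilyl)oxy]-2,6,6-trimethylcyclohex-2-en-1-yl]ethan-1-ol | OCC[C@H]1C(C)=CC(O[Si](C)(C)C(C)(C)C)CC1(C)C
F8 | step 10 | tert-butyl{[(1RS,4R)-4-(2-iodoethyl)-3,5,5-trimethylcyclohex-2-en-1-yl]oxy}dimethylsilane | ICC[C@H]1C(C)=CC(O[Si](C)(C)C(C)(C)C)CC1(C)C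
F9 | step 10 | (2Z)-2-{2-[(1R,4RS)-4-[(tert-butyldimethylsilyl)oxy]-2,6,6-trimethylcyclohex-2-en-1-yl]ethyl}-3-iodoprop-2-en-1-ol | OC/C(CC[C@H]1C(C)=CC(O[Si](C)(C)C(C)(C)C)CC1(C)C)=C\I
F10 | step 28 | methyl (2Z)-3-iodo-2-{2-[(1R)-2,6,6-trimethyl-4-oxocyclohex-2-en-1-yl]ethyl}prop-2-enoate | COC(=O)/C(CC[C@H]1C(C)=CC(=O)CC1(C)C)=C\I
F11 | step 28 | methyl (2Z,6E,8E,10E,12E,14E,16E)-17-[(1S,4S,6R)-4-hydroxy-2,2,6-trimethyl-7-oxabicyclo[4.1.0]heptan-1-yl]-6,11,15-trimethyl-2-{2-[(1R)-2,6,6-trimethyl-4-oxocyclohex-2-en-1-yl]ethyl}heptadeca-2,6,8,10,12,14,16-heptaen-4-ynoate | COC(=O)/C(CC[C@H]1C(C)=CC(=O)CC1(C)C)=C\C#C/C(C)=C/C=C/C=C(C)/C=C/C=C(C)/C=C/[C@@]12O[C@]1(C)C[C@@H](O)CC2(C)C
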